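**Retrosynthetic overview**

1. Feature: the quinone ring (C1, C2, C3, C4, C4a, C8a) has one olefinic bond, C2=C3, lying between the carbonyl carbons C1 and C4, which sit on adjacent carbons (C8a, C4a) of the benzenoid ring; each carbonyl can be carried as a secondary carbinol on an ortho-disubstituted 1,4-dimethoxybenzene.
2. Endgame: 21 ⇐ dimethyl ether 19 (oxidative demethylation by way of the 1,4,5,8-tetraone) ⇐ alcohol 17 + tiglic acid 18 ⇐ silyl ether quinone 16 ⇐ ene-diol 15.
3. Key disconnection: C2=C3 of 15 by ring-closing metathesis of diene-diol 14; the quinone ring is the only ring made, the benzenoid ring is bought.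
4. 14 ⇐ C1–C8a bond: aryllithium from bromo carbinol 12 (C4 from DMF, C3 from vinylmagnesium bromide) + 2-methylidene aldehyde 7 (its CHO becomes C1, its methylidene-bearing carbon C2).
5. 7 ⇐ (R)-epoxy ester 1 + isobutenyl Grignard 2; the C1′ (S) centre comes from the chiral pool and its C–O bond is never broken afterwards.

Key step: step 8

Assumption: ethyl 2-[(2R)-oxiran-2-yl]acetate (1) is taken as a purchasable enantiopure epoxide, and the two carbinol centres made in steps 6 and 7 are carried as mixtures because step 9 removes them.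

**Route**

Step 1
Reactants: 1 ethyl 2-[(2R)-oxiran-2-yl]acetate; 2 (2-methylprop-1-en-1-yl)magnesium bromide
Product: 3 ethyl (3S)-3-hydroxy-6-methylhept-5-enoate
Conditions: 2 (1.5 equiv), CuI (10 mol%), THF, −40 → −20 °C; aq. work-up
Reagents that add atoms: none
Why: Copper-catalysed SN2 opening of the terminal epoxide by the alkenyl Grignard at the unhindered CH2 outruns attack on the ester at low temperature, and because the C3–O bond is not broken the (R)-epoxide gives the (S)-carbinol (the descriptor changes only through CIP priorities).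

Step 2
Reactants: 3 ethyl (3S)-3-hydroxy-6-methylhept-5-enoate
Product: 4 ethyl (3S)-3-[(tert-butyldimethylsilyl)oxy]-6-methylhept-5-enoate
Conditions: TBSCl, imidazole, DMF, rt
Reagents that add atoms: tert-butyldimethylsilyl chloride, CC(C)(C)[Si](C)(C)Cl
Why: Standard imidazole-promoted silylation of a secondary alcohol at oxygen, with retention at C3.

Step 3
Reactants: 4 ethyl (3S)-3-[(tert-butyldimethylsilyl)oxy]-6-methylhept-5-enoate
Product: 5 (3S)-3-[(tert-butyldimethylsilyl)oxy]-6-methylhept-5-enal
Conditions: DIBAL-H (1.1 equiv), CH2Cl2, −78 °C; MeOH, then aq. Rochelle salt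
Reagents that add atoms: none
Why: Partial reduction of the ester by DIBAL-H stops at the aluminium hemiacetal at −78 °C (aided by the β-silyloxy group), which releases the aldehyde on work-up.

Step 4
Reactants: 5 (3S)-3-[(tert-butyldimethylsilyl)oxy]-6-methylhept-5-enal
Product: 7 (3S)-3-[(tert-butyldimethylsilyl)oxy]-6-methyl-2-methylidenehept-5-enal, via Mannich base 6 (not isolated)
Conditions: Eschenmoser's salt (2.5 equiv), Et3N (5 equiv), CH2Cl2, rt
Reagents that add atoms: N,N-dimethylmethyleneiminium iodide, C=[N+](C)C.[I-]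
Why: Mannich reaction of the aldehyde with the iminium salt followed by amine-promoted loss of dimethylamine (α-methylenation) gives the enal, and C3 is not epimerised because enolisation involves only C2.

Step 5
Reactants: 8 2-bromo-1,4-dimethoxybenzene
Product: 10 2-bromo-3,6-dimethoxybenzaldehyde, via aryllithium 9 (not isolated)
Conditions: LDA (1.1 equiv), THF, −78 °C; DMF, −78 → 0 °C; aq. work-up
Reagents that add atoms: N,N-dimethylformamide, CN(C)C=O
Why: Directed ortho-metalation removes the ring proton flanked by bromine and methoxy (the most acidic site) at a temperature where halogen migration and aryne formation are slow, and DMF formylates the aryllithium.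

Step 6
Reactants: 10 2-bromo-3,6-dimethoxybenzaldehyde; 11 vinylmagnesium bromide
Product: 12 1-(2-bromo-3,6-dimethoxyphenyl)prop-2-en-1-ol (racemic)
Conditions: 11 (1.2 equiv), THF, −78 → 0 °C; aq. work-up
Reagents that add atoms: none
Why: Grignard 1,2-addition to the aldehyde gives the vinyl carbinol, formed racemic without consequence because this centre is oxidised in step 9.

Step 7
Reactants: 12 1-(2-bromo-3,6-dimethoxyphenyl)prop-2-en-1-ol; 7 (3S)-3-[(tert-butyldimethylsilyl)oxy]-6-methyl-2-methylidenehept-5-enal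
Product: 14 (3S)-3-[(tert-butyldimethylsilyl)oxy]-1-[2-(1-hydroxyprop-2-en-1-yl)-3,6-dimethoxyphenyl]-6-methyl-2-methylidenehept-5-en-1-ol (mixture at both carbinol carbons), via dilithio species 13 (not isolated)
Conditions: 12 (1.3 equiv), n-BuLi (2.6 equiv), THF, −78 °C; then 7 (1.0 equiv), −78 °C; H2O quench
Reagents that add atoms: none
Why: The first equivalent of n-BuLi deprotonates the hydroxyl and the second effects bromine–lithium exchange (Parham-type), after which the aryllithium adds 1,2 to the non-enolisable enal; the new carbinol centre forms without control and is erased in step 9, while the silyloxy centre is untouched.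

Step 8
Reactants: 14 (3S)-3-[(tert-butyldimethylsilyl)oxy]-1-[2-(1-hydroxyprop-2-en-1-yl)-3,6-dimethoxyphenyl]-6-methyl-2-methylidenehept-5-en-1-ol
Product: 15 2-[(1S)-1-[(tert-butyldimethylsilyl)oxy]-4-methylpent-3-en-1-yl]-5,8-dimethoxy-1,4-dihydronaphthalene-1,4-diol (mixture at C1 and C4)
Conditions: Hoveyda–Grubbs II (10 mol%), 1,4-benzoquinone (20 mol%), degassed toluene (0.005 M), 60 °C, argon sparge
Reagents that add atoms: none
Why: This is a ring-closing olefin metathesis by the Chauvin mechanism: the ruthenium carbene exchanges onto the unhindered vinyl carbinol, the new alkylidene cycloadds intramolecularly to the 1,1-disubstituted alkene, and cycloreversion of the ruthenacyclobutane expels ethene and leaves the trisubstituted C2=C3 bond. The closest known reaction type is the metathesis of ortho-bis(1-hydroxyallyl)arenes to 1,4-dihydronaphthalene-1,4-diols that are then oxidised to naphthoquinones. The one ring closed is the six-membered carbocycle C1–C2=C3–C4–C4a–C8a, closed at C2=C3, with the ortho-disubstituted benzene holding the two alkenes within reach. No stereocentre is created; the C1 and C4 carbinols stay as a mixture that step 9 removes, and the (S) silyloxy centre is not involved. The step needs the two terminal alkenes to react in preference to the prenyl alkene, which the substrate secures because that trisubstituted alkene is slow to engage and could close only a four- or nine-membered ring. It also needs suppression of ruthenium hydride isomerisation of the allylic alcohols to ketones, for which benzoquinone is added, the solution is kept dilute and ethene is purged.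

Step 9
Reactants: 15 2-[(1S)-1-[(tert-butyldimethylsilyl)oxy]-4-methylpent-3-en-1-yl]-5,8-dimethoxy-1,4-dihydronaphthalene-1,4-diol
Product: 16 2-[(1S)-1-[(tert-butyldimethylsilyl)oxy]-4-methylpent-3-en-1-yl]-5,8-dimethoxynaphthalene-1,4-dione
Conditions: Dess–Martin periodinane (3 equiv), pyridine, CH2Cl2, 0 °C → rt
Reagents that add atoms: none
Why: Dess–Martin oxidation of the two benzylic/allylic carbinols (or of the hydroquinone tautomer that may arise after the first oxidation) converges on the 2-ene-1,4-dione, that is the naphthoquinone, under buffered conditions that avoid acid-induced dehydration, and both uncontrolled carbinol centres vanish.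

Step 10
Reactants: 16 2-[(1S)-1-[(tert-butyldimethylsilyl)oxy]-4-methylpent-3-en-1-yl]-5,8-dimethoxynaphthalene-1,4-dione
Product: 17 2-[(1S)-1-hydroxy-4-methylpent-3-en-1-yl]-5,8-dimethoxynaphthalene-1,4-dione
Conditions: HF·pyridine, pyridine, THF, 0 °C → rt
Reagents that add atoms: none
Why: Fluoride-driven cleavage of the secondary silyl ether proceeds under buffered, non-basic conditions that the quinone tolerates, and the C1′–O bond is not broken.

Step 11
Reactants: 17 2-[(1S)-1-hydroxy-4-methylpent-3-en-1-yl]-5,8-dimethoxynaphthalene-1,4-dione; 18 tiglic acid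
Product: 19 (1S)-1-(5,8-dimethoxy-1,4-dioxo-1,4-dihydronaphthalen-2-yl)-4-methylpent-3-en-1-yl (2E)-2-methylbut-2-enoate
Conditions: 18 (2 equiv), DCC (2 equiv), DMAP (0.2 equiv), CH2Cl2, 0 °C → rt
Reagents that add atoms: none
Why: Steglich esterification acylates the only hydroxyl at oxygen, so C1′ keeps its configuration, and the thermodynamically preferred (E)-tiglate geometry is retained.

Step 12
Reactants: 19 (1S)-1-(5,8-dimethoxy-1,4-dioxo-1,4-dihydronaphthalen-2-yl)-4-methylpent-3-en-1-yl (2E)-2-methylbut-2-enoate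
Product: 21 (1S)-1-(5,8-dihydroxy-1,4-dioxo-1,4-dihydronaphthalen-2-yl)-4-methylpent-3-en-1-yl (2E)-2-methylbut-2-enoate, via diquinone 20 (not isolated)
Conditions: AgO (4 equiv), 6 M HNO3, acetone, 0 °C → rt, 10 min; extract into CHCl3; shake with aq. L-ascorbic acid, 0 °C
Reagents that add atoms: water, O
Why: In this Rapoport-type oxidative demethylation Ag(II) oxidises the para-dimethoxy ring, water adds at the two ipso carbons and methanol leaves to give the 1,4,5,8-tetraone, which is a strong oxidant and is reduced by ascorbic acid in one two-electron step to the naphthazarin without reaching the hydroquinone level that could expel the ester; the naphthazarin tautomers interconvert, so the product is the target as drawn.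

**Compound list**

1 | ethyl 2-[(2R)-oxiran-2-yl]acetate | CCOC(=O)C[C@@H]1CO1 | starting material
2 | (2-methylprop-1-en-1-yl)magnesium bromide | CC(C)=C[Mg]Br | starting material
3 | ethyl (3S)-3-hydroxy-6-methylhept-5-enoate | CCOC(=O)C[C@@H](O)CC=C(C)C | intermediate
4 | ethyl (3S)-3-[(tert-butyldimethylsilyl)oxy]-6-methylhept-5-enoate | CC(C)(C)[Si](C)(C)O[C@@H](CC=C(C)C)CC(=O)OCC | intermediate
5 | (3S)-3-[(tert-butyldimethylsilyl)oxy]-6-methylhept-5-enal | CC(C)(C)[Si](C)(C)O[C@@H](CC=C(C)C)CC=O | intermediate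
6 | (3S)-3-[(tert-butyldimethylsilyl)oxy]-2-[(dimethylamino)methyl]-6-methylhept-5-enal (Mannich base, C2 epimers, formed in the flask) | CC(C)(C)[Si](C)(C)O[C@@H](CC=C(C)C)C(CN(C)C)C=O | intermediate
7 | (3S)-3-[(tert-butyldimethylsilyl)oxy]-6-methyl-2-methylidenehept-5-enal | CC(C)(C)[Si](C)(C)O[C@@H](CC=C(C)C)C(=C)C=O | intermediate
8 | 2-bromo-1,4-dimethoxybenzene | COc1ccc(OC)c(Br)c1 | starting material
9 | (2-bromo-3,6-dimethoxyphenyl)lithium (formed in the flask) | [Li]c1c(Br)c(OC)ccc1OC | intermediate
10 | 2-bromo-3,6-dimethoxybenzaldehyde | COc1ccc(OC)c(C=O)c1Br | intermediate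
11 | vinylmagnesium bromide | C=C[Mg]Br | starting material
12 | 1-(2-bromo-3,6-dimethoxyphenyl)prop-2-en-1-ol (racemic) | C=CC(O)c1c(Br)c(OC)ccc1OC | intermediate
13 | lithium 1-(2-lithio-3,6-dimethoxyphenyl)prop-2-en-1-olate (formed in the flask) | C=CC(O[Li])c1c([Li])c(OC)ccc1OC | intermediate
14 | (3S)-3-[(tert-butyldimethylsilyl)oxy]-1-[2-(1-hydroxyprop-2-en-1-yl)-3,6-dimethoxyphenyl]-6-methyl-2-methylidenehept-5-en-1-ol (mixture at both carbinol carbons) | CC(C)(C)[Si](C)(C)O[C@@H](CC=C(C)C)C(=C)C(O)c1c(OC)ccc(OC)c1C(O)C=C | intermediate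
15 | 2-[(1S)-1-[(tert-butyldimethylsilyl)oxy]-4-methylpent-3-en-1-yl]-5,8-dimethoxy-1,4-dihydronaphthalene-1,4-diol (mixture at C1 and C4) | CC(C)(C)[Si](C)(C)O[C@@H](CC=C(C)C)C1=CC(O)c2c(OC)ccc(OC)c2C1O | intermediate
16 | 2-[(1S)-1-[(tert-butyldimethylsilyl)oxy]-4-methylpent-3-en-1-yl]-5,8-dimethoxynaphthalene-1,4-dione | CC(C)(C)[Si](C)(C)O[C@@H](CC=C(C)C)C1=CC(=O)c2c(OC)ccc(OC)c2C1=O | intermediate
17 | 2-[(1S)-1-hydroxy-4-methylpent-3-en-1-yl]-5,8-dimethoxynaphthalene-1,4-dione | O[C@@H](CC=C(C)C)C1=CC(=O)c2c(OC)ccc(OC)c2C1=O | intermediate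
18 | tiglic acid, (2E)-2-methylbut-2-enoic acid | C/C=C(\C)C(=O)O | starting material
19 | (1S)-1-(5,8-dimethoxy-1,4-dioxo-1,4-dihydronaphthalen-2-yl)-4-methylpent-3-en-1-yl (2E)-2-methylbut-2-enoate | C/C=C(\C)C(=O)O[C@@H](CC=C(C)C)C1=CC(=O)c2c(OC)ccc(OC)c2C1=O | intermediate
20 | (1S)-4-methyl-1-(1,4,5,8-tetraoxo-1,4,5,8-tetrahydronaphthalen-2-yl)pent-3-en-1-yl (2E)-2-methylbut-2-enoate (formed in the flask) | C/C=C(\C)C(=O)O[C@@H](CC=C(C)C)C1=CC(=O)C2=C(C1=O)C(=O)C=CC2=O | intermediate
21 | (1S)-1-(5,8-dihydroxy-1,4-dioxo-1,4-dihydronaphthalen-2-yl)-4-methylpent-3-en-1-yl (2E)-2-methylbut-2-enoate | C/C=C(\C)C(=O)O[C@@H](CC=C(C)C)C1=CC(=O)c2c(O)ccc(O)c2C1=O | target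

**Step count and risks**

Total steps: 12. Longest linear sequence: 10 steps (steps 1–4, then 7–12); steps 5 and 6 form the second branch.

Step 8 (key ring-closing metathesis). The free bis-allylic 1,4-diol may divert the catalyst, through ruthenium hydride isomerisation of the vinyl carbinol to an ethyl ketone or through binding of ruthenium by the diol, before the hindered 1,1-disubstituted alkene is engaged. The fallback sets out from 14. Both carbinols are capped as trimethylsilyl ethers (TMSCl, imidazole, CH2Cl2) to give (3S)-3-(tert-butyldimethylsilyloxy)-1-[3,6-dimethoxy-2-(1-trimethylsilyloxyprop-2-enyl)phenyl]-6-methyl-2-methylidene-1-trimethylsilyloxyhept-5-ene F1. Metathesis of this hydroxyl-free diene (Hoveyda–Grubbs II, toluene, 80 °C) should give 2-[(1S)-1-(tert-butyldimethylsilyloxy)-4-methylpent-3-enyl]-5,8-dimethoxy-1,4-bis(trimethylsilyloxy)-1,4-dihydronaphthalene F2. K2CO3 in MeOH then removes the two TMS groups while the TBS ether stays, which comes back to the route at 15.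

Step 12 (oxidative demethylation). The acidic oxidising medium may degrade the tiglate side chain (solvolysis of the C1′–O bond, oxidation of the two electron-rich alkenes), and the reduction may overshoot and expel the acyloxy group. The fallback sets out from 16, so that the ester is installed last. AgO/HNO3 on the silyl ether gives 2-[(1S)-1-(tert-butyldimethylsilyloxy)-4-methylpent-3-enyl]naphthalene-1,4,5,8-tetraone F3, which is reduced in the flask with ascorbic acid to 2-[(1S)-1-(tert-butyldimethylsilyloxy)-4-methylpent-3-enyl]-5,8-dihydroxynaphthalene-1,4-dione F4. HF·pyridine gives 5,8-dihydroxy-2-[(1S)-1-hydroxy-4-methylpent-3-enyl]naphthalene-1,4-dione (alkannin) F5. Steglich esterification of this triol with tiglic acid 18 (DCC, DMAP, CH2Cl2, 0 °C) should be selective for the side-chain hydroxyl, because the two peri hydroxyls are locked in hydrogen bonds to the quinone carbonyls, and comes back to the route at 21.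

Step 7 (aryllithium addition). The dianion may form incompletely or react sluggishly, so that proton return, butylation or attack of residual n-BuLi on the enal competes with the wanted 1,2-addition. The fallback sets out from 10 and adds the vinyl group last. Acetalisation (HC(OMe)3, cat. TsOH, MeOH) gives 2-bromo-3-(dimethoxymethyl)-1,4-dimethoxybenzene F6. Bromine–lithium exchange (n-BuLi, THF, −78 °C) gives the monoanionic [2-(dimethoxymethyl)-3,6-dimethoxyphenyl]lithium F7, which adds to 7 to give (3S)-3-(tert-butyldimethylsilyloxy)-1-[2-(dimethoxymethyl)-3,6-dimethoxyphenyl]-6-methyl-2-methylidenehept-5-en-1-ol F8. Mild aqueous acid (PPTS, acetone/H2O) unmasks the aldehyde, which closes to 3-[(3S)-3-(tert-butyldimethylsilyloxy)-6-methylhepta-1,5-dien-2-yl]-4,7-dimethoxy-1,3-dihydro-2-benzofuran-1-ol F9. Excess vinylmagnesium bromide 11 opens this lactol through its hydroxy aldehyde form and comes back to the route at 14.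

**Further compounds**

F1 | step 8 | (3S)-3-(tert-butyldimethylsilyloxy)-1-[3,6-dimethoxy-2-(1-trimethylsilyloxyprop-2-enyl)phenyl]-6-methyl-2-methylidene-1-trimethylsilyloxyhept-5-ene | CC(C)(C)[Si](C)(C)O[C@@H](CC=C(C)C)C(=C)C(O[Si](C)(C)C)c1c(OC)ccc(OC)c1C(O[Si](C)(C)C)C=C
F2 | step 8 | 2-[(1S)-1-(tert-butyldimethylsilyloxy)-4-methylpent-3-enyl]-5,8-dimethoxy-1,4-bis(trimethylsilyloxy)-1,4-dihydronaphthalene | CC(C)(C)[Si](C)(C)O[C@@H](CC=C(C)C)C1=CC(O[Si](C)(C)C)c2c(OC)ccc(OC)c2C1O[Si](C)(C)C
F3 | step 12 | 2-[(1S)-1-(tert-butyldimethylsilyloxy)-4-methylpent-3-enyl]naphthalene-1,4,5,8-tetraone | CC(C)(C)[Si](C)(C)O[C@@H](CC=C(C)C)C1=CC(=O)C2=C(C1=O)C(=O)C=CC2=O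
F4 | step 12 | 2-[(1S)-1-(tert-butyldimethylsilyloxy)-4-methylpent-3-enyl]-5,8-dihydroxynaphthalene-1,4-dione | CC(C)(C)[Si](C)(C)O[C@@H](CC=C(C)C)C1=CC(=O)c2c(O)ccc(O)c2C1=O
F5 | step 12 | 5,8-dihydroxy-2-[(1S)-1-hydroxy-4-methylpent-3-enyl]naphthalene-1,4-dione (alkannin) | O[C@@H](CC=C(C)C)C1=CC(=O)c2c(O)ccc(O)c2C1=O
F6 | step 7 | 2-bromo-3-(dimethoxymethyl)-1,4-dimethoxybenzene | COc1ccc(OC)c(C(OC)OC)c1Br
F7 | step 7 | [2-(dimethoxymethyl)-3,6-dimethoxyphenyl]lithium | COc1ccc(OC)c(C(OC)OC)c1[Li]
F8 | step 7 | (3S)-3-(tert-butyldimethylsilyloxy)-1-[2-(dimethoxymethyl)-3,6-dimethoxyphenyl]-6-methyl-2-methylidenehept-5-en-1-ol | CC(C)(C)[Si](C)(C)O[C@@H](CC=C(C)C)C(=C)C(O)c1c(OC)ccc(OC)c1C(OC)OC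
F9 | step 7 | 3-[(3S)-3-(tert-butyldimethylsilyloxy)-6-methylhepta-1,5-dien-2-yl]-4,7-dimethoxy-1,3-dihydro-2-benzofuran-1-ol | CC(C)(C)[Si](C)(C)O[C@@H](CC=C(C)C)C(=C)C1OC(O)c2c(OC)ccc(OC)c12
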